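**Retrosynthetic overview**
1. Locants follow 1H-isochromene numbering (C1, O2, C3, C4, C4a, C5–C8, C8a); ring A is the carbocycle and ring B the pyran. The endgame is C5 chlorination and O8 desilylation of the 5-H, 8-O-TBS bicycle.
2. Key disconnection: C4a–C8a and C3=C4 are cut together. This opens both rings to a dienoate ester of a (hydroxymethyl)dihydrofuran that carries a 4-chlorobut-2-ynoyl group, with PPh3 as the only stoichiometric partner.
3. Enabling feature: rings B and A share the push–pull chain O2–C3=C4–C4a=C5–C6=O, so C3 is an ester carbon, C4 an ylide carbon and C4a a Michael terminus. On ring A the 7-OH and the 8a-acetyl group are 1,3-cis, so they can be tied as a 2-methyl-4,5-dihydrofuran whose nucleophilic enol ether carbon is C8a.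
4. Ring order: temporary dihydrofuran (early), then ring A, then ring B (both in the key step); water in the work-up then opens the temporary ring.
5. Precursor: O2–C3 by esterification, C5–C6 by Weinreb ketone synthesis, acetyl by Wacker oxidation, C8–C8a by asymmetric allylboration, C7 from the L-lactic acid dioxolanone. The side-chain acid comes from (S)-2-methylbutan-1-ol by Wittig and HWE olefinations.

Key step: step 16

Assumption: the 7-OH/8a-acetyl pair is written as the open hydroxy ketone, as in the target, although it may equilibrate with its bridged hemiketal; buta-2,3-dien-1-ol and (2S,5S)-2-tert-butyl-5-methyl-1,3-dioxolan-4-one are taken as catalogue chemicals.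

Step 1
Reactants: 1 (S)-2-methylbutan-1-ol
Product: 2 (S)-2-methylbutanal
Conditions: TEMPO (cat.), PhI(OAc)2, CH2Cl2, 0 to 23 °C
Reagents that add atoms: none
Why: TEMPO/oxoammonium oxidation of a primary alcohol stops at the aldehyde under non-basic conditions, so the side-chain stereocentre taken from the chiral pool should not epimerise.

Step 2
Reactants: 2 (S)-2-methylbutanal
Product: 3 (2E,4S)-2,4-dimethylhex-2-enal
Conditions: Ph3P=C(CH3)CHO, CH2Cl2, 40 °C
Reagents that add atoms: 2-(triphenylphosphoranylidene)propanal, CC(C=O)=P(c1ccccc1)(c1ccccc1)c1ccccc1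
Why: Wittig olefination with a stabilised formyl ylide should give the (E)-trisubstituted enal and leaves the adjacent stereocentre untouched.

Step 3
Reactants: 3 (2E,4S)-2,4-dimethylhex-2-enal
Product: 4 ethyl (2E,4E,6S)-4,6-dimethylocta-2,4-dienoate
Conditions: (EtO)2P(O)CH2CO2Et, NaH, THF, 0 to 23 °C
Reagents that add atoms: triethyl phosphonoacetate, CCOC(=O)CP(=O)(OCC)OCC
Why: Horner–Wadsworth–Emmons olefination of an enal with a phosphonoacetate anion is reliably E-selective and completes the (2E,4E)-diene.

Step 4
Reactants: 4 ethyl (2E,4E,6S)-4,6-dimethylocta-2,4-dienoate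
Product: 5 (2E,4E,6S)-4,6-dimethylocta-2,4-dienoic acid
Conditions: LiOH, THF/MeOH/H2O, 23 °C; 1 M HCl
Reagents that add atoms: lithium hydroxide, [Li+].[OH-]
Why: Saponification of an unhindered ethyl ester, to which the conjugated diene and the remote stereocentre are inert.

Step 5
Reactants: 6 buta-2,3-dien-1-ol
Product: 7 tert-butyl(buta-2,3-dienyloxy)dimethylsilane
Conditions: TBSCl, imidazole, CH2Cl2, 23 °C
Reagents that add atoms: tert-butyldimethylsilyl chloride, CC(C)(C)[Si](C)(C)Cl
Why: Standard silylation of a primary alcohol, which leaves the allene untouched.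

Step 6
Reactants: 8 (2S,5S)-2-tert-butyl-5-methyl-1,3-dioxolan-4-one
Product: 10 (2S,5R)-2-tert-butyl-5-(hydroxymethyl)-5-methyl-1,3-dioxolan-4-one, via lithium enolate 9 (not isolated)
Conditions: LiN(i-Pr)2, THF, −78 °C; CH2O (gas), −78 °C; AcOH
Reagents that add atoms: formaldehyde, C=O
Why: Aldol addition of the dioxolanone enolate to formaldehyde on the face anti to the tert-butyl group (self-regeneration of the stereocentre) replaces H by CH2OH with retention and so sets the quaternary C7 as R.

Step 7
Reactants: 10 (2S,5R)-2-tert-butyl-5-(hydroxymethyl)-5-methyl-1,3-dioxolan-4-one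
Product: 11 (2S,5R)-5-formyl analogue of 10 (C8 aldehyde)
Conditions: Dess–Martin periodinane, CH2Cl2, 23 °C
Reagents that add atoms: none
Why: Dess–Martin oxidation under neutral conditions gives a non-enolisable aldehyde and leaves the acylal ring intact.

Step 8
Reactants: 11 C8 aldehyde; 7 tert-butyl(buta-2,3-dienyloxy)dimethylsilane
Product: 13 (7R,8R)-homoallylic alcohol (dioxolanone bearing CH(OH)–CH(CH2OTBS)–CH=CH2), via allylborane 12 (not isolated)
Conditions: 7, (+)-Ipc2BH, THF, 0 °C; 11, −78 to −20 °C; H2O2, pH 7 buffer, 0 °C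
Reagents that add atoms: none
Why: Hydroboration of the terminal allene C=C puts boron on the CH2 terminus. The resulting γ-substituted allylborane adds through a closed Zimmerman–Traxler chair (Brown-type allylboration), in which the Ipc groups choose the aldehyde face that gives 8R, expected to coincide with the polar Felkin–Anh face; the C8a centre formed alongside is erased in step 12.

Step 9
Reactants: 13 (7R,8R)-homoallylic alcohol
Product: 14 8-O-TBS ether of 13
Conditions: TBSOTf, 2,6-lutidine, CH2Cl2, 0 °C
Reagents that add atoms: tert-butyldimethylsilyl triflate, CC(C)(C)[Si](C)(C)OS(=O)(=O)C(F)(F)F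
Why: Silyl triflate silylation copes with the hindered secondary alcohol and blocks O8 against retro-aldol cleavage and against later oxa-Michael addition.

Step 10
Reactants: 14 8-O-TBS ether of 13
Product: 15 (7R,8R)-α-hydroxy Weinreb amide with free tertiary 7-OH
Conditions: MeNH(OMe)·HCl, i-PrMgCl, THF, −20 to 0 °C
Reagents that add atoms: N,O-dimethylhydroxylamine hydrochloride, CNOC.Cl
Why: Weinreb aminolysis of the activated acylal lactone, whose hemiacetal alkoxide collapses to pivalaldehyde and so frees the 7-OH without touching either stereocentre.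

Step 11
Reactants: 15 (7R,8R)-α-hydroxy Weinreb amide
Product: 16 γ-hydroxy methyl ketone (in equilibrium with its five-membered hemiketal)
Conditions: PdCl2 (cat.), CuCl, O2 (1 atm), DMF/H2O, 23 °C
Reagents that add atoms: water, O
Why: Tsuji–Wacker oxidation of the terminal vinyl group is Markovnikov-selective, and 5-exo participation of the 7-OH leads to the same hydroxy ketone/hemiketal.

Step 12
Reactants: 16 γ-hydroxy methyl ketone
Product: 17 (7R,8R)-2-methyl-4,5-dihydrofuran (O7 bound to the former ketone carbon, C8a sp2, C6 amide trans to 8-OTBS)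
Conditions: PPTS (cat.), 4 Å MS, toluene, 80 °C
Reagents that add atoms: none
Why: Acid-catalysed dehydration of the cyclic hemiketal is reversible through the common oxocarbenium ion. It should therefore settle on the thermodynamically favoured endocyclic tetrasubstituted enol ether, which erases the C8a centre and masks both the 7-OH and the acetyl group.

Step 13
Reactants: 17 (7R,8R)-2-methyl-4,5-dihydrofuran
Product: 18 primary allylic alcohol (free C1–OH)
Conditions: TBAF (1 equiv), THF, 0 °C
Reagents that add atoms: none
Why: Fluoride cleaves the unhindered primary silyl ether much faster than the secondary one flanked by the quaternary C7, and the basic medium spares the enol ether.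

Step 14
Reactants: 18 primary allylic alcohol; 5 (2E,4E,6S)-4,6-dimethylocta-2,4-dienoic acid
Product: 19 dienoate ester (O2–C3 bond in place)
Conditions: DCC, DMAP (cat.), CH2Cl2, 0 to 23 °C
Reagents that add atoms: none
Why: Steglich esterification is acid-free, so the ionisable allylic alcohol on the enol ether should be acylated without rearrangement.

Step 15
Reactants: 19 dienoate ester
Product: 20 4-chlorobut-2-ynoyl ketone (chloro-ynone ester)
Conditions: HC≡CCH2Cl, EtMgBr, THF, 0 °C; 19, −20 to 0 °C; aq. NH4Cl
Reagents that add atoms: propargyl chloride, C#CCCl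
Why: In the Weinreb ketone synthesis the chelated tetrahedral intermediate stops at the ynone, and an alkynyl Grignard reagent should not attack the conjugated dienoate at this temperature.

Step 16
Reactants: 20 chloro-ynone ester
Product: 25 (7R,8R,8aS)-8-O-TBS-5-deschloro target, via propargylic phosphonium chloride 21 (not isolated), via allenyl phosphonium chloride 22 (not isolated), via ring A ylide 23 (not isolated), via bridged enol ether 24 (not isolated)
Conditions: PPh3 (1.0 equiv), MeCN (0.005 M), 0 to 23 °C; Et3N (0.05 equiv), 40 °C; Et3N (2 equiv), 70 °C; THF/pH 4 citrate buffer, 23 °C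
Reagents that add atoms: water, O
Why: Proposed new method: SN2 displacement of the propargylic chloride by PPh3 gives 21, which a trace of base equilibrates with the allenyl tautomer 22, whose central carbon C4a is the β-carbon of both the C6 ketone and the phosphonium group; the neutral enol ether carbon C8a adds to it and, after loss of a proton from the methyl group next to the ring oxygen, the carbanion created at C4 is the vinylogous acyl ylide 23, which olefinates the only carbonyl group within reach, the C3 ester carbonyl, to give 24 and Ph3PO, and mild aqueous acid then hydrolyses only the simple bridged enol ether to the 7-OH/8a-acetyl pair. The closest known reaction types are the Schweizer-type annulation (conjugate addition of a nucleophile to a vinyl- or allenylphosphonium salt, then intramolecular Wittig reaction) and the intramolecular Wittig olefination of ester carbonyls that converts acyloxybenzyl and (acyloxymethyl)benzyl phosphonium salts into benzofurans and 1H-isochromenes with Et3N; new are the enol ether as carbon nucleophile and the merger of the two events. Ring A closes by in-plane attack on the exocyclic C4a=C4 π bond of the allene (6-exo, equivalent to 6-endo-dig on the ynone tautomer), and ring B closes by 6-exo-trig attack of C4 on the ester C=O through the oxaphosphetane. The only new stereocentre, C8a, is fixed by geometry: the C6 arm sits on C7 of the five-membered ring and can reach C8a only from its own face, which is also anti to the 8-OTBS group, and the persisting O7–carbon bridge forces the future acetyl group cis to O7. The step needs carbon attack without β-elimination, which the substrate secures because no enolate is ever present (the C1 acyloxy group cannot leave by E1cB and the acetyl methyl cannot attack the ester), O7 is locked in the ring (no 3(2H)-furanone from the ynone), O8 is silylated, and only C4–H is acidic enough for Et3N.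

Step 17
Reactants: 25 (7R,8R,8aS)-8-O-TBS-5-deschloro target
Product: 26 8-O-TBS ether of the target
Conditions: NCS, MeCN, 0 to 23 °C, dark
Reagents that add atoms: N-chlorosuccinimide, O=C1CCC(=O)N1Cl
Why: Electrophilic chlorination should occur at C5, the nucleophilic terminus of the dienol ether O2–C3=C4–C4a=C5 and α-carbon of the vinylogous ester, which is the known halogenation site of azaphilone-type isochromenones.

Step 18
Reactants: 26 8-O-TBS ether of the target
Product: 27 target CNP0307047.1
Conditions: HF·pyridine, pyridine, THF, 0 to 23 °C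
Reagents that add atoms: none
Why: Fluoride-driven Si–O cleavage under weakly acidic conditions avoids the basic media in which the β-hydroxy ketone unit could undergo retro-aldol or retro-Claisen cleavage, and no stereocentre is touched.

**Compound list**
1 | (S)-2-methylbutan-1-ol | CC[C@H](C)CO | starting material
2 | (S)-2-methylbutanal | CC[C@H](C)C=O | intermediate
3 | (2E,4S)-2,4-dimethylhex-2-enal | CC[C@H](C)/C=C(C)/C=O | intermediate
4 | ethyl (2E,4E,6S)-4,6-dimethylocta-2,4-dienoate | CC[C@H](C)/C=C(C)/C=C/C(=O)OCC | intermediate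
5 | (2E,4E,6S)-4,6-dimethylocta-2,4-dienoic acid | CC[C@H](C)/C=C(C)/C=C/C(=O)O | intermediate
6 | buta-2,3-dien-1-ol | C=C=CCO | starting material
7 | tert-butyl(buta-2,3-dienyloxy)dimethylsilane | C=C=CCO[Si](C)(C)C(C)(C)C | intermediate
8 | (2S,5S)-2-tert-butyl-5-methyl-1,3-dioxolan-4-one | O=C1O[C@@H](C(C)(C)C)O[C@H]1C | starting material
9 | lithium enolate of 8 | [Li+].[O-]C1=C(C)O[C@H](C(C)(C)C)O1 | intermediate
10 | (2S,5R)-2-tert-butyl-5-(hydroxymethyl)-5-methyl-1,3-dioxolan-4-one | O=C1O[C@@H](C(C)(C)C)O[C@]1(C)CO | intermediate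
11 | (2S,5R)-5-formyl analogue of 10 (C8 aldehyde) | O=C1O[C@@H](C(C)(C)C)O[C@]1(C)C=O | intermediate
12 | [4-(TBSO)but-2-enyl]bis(isopinocampheyl)borane (alkene geometry and Ipc centres not drawn) | CC1C(CC2CC1C2(C)C)B(CC=CCO[Si](C)(C)C(C)(C)C)C1CC2CC(C1C)C2(C)C | intermediate
13 | (7R,8R)-homoallylic alcohol (C8a set by the borane geometry, not specified, erased in step 12) | O=C1O[C@@H](C(C)(C)C)O[C@]1(C)[C@H](O)C(CO[Si](C)(C)C(C)(C)C)C=C | intermediate
14 | 8-O-TBS ether of 13 | O=C1O[C@@H](C(C)(C)C)O[C@]1(C)[C@H](O[Si](C)(C)C(C)(C)C)C(CO[Si](C)(C)C(C)(C)C)C=C | intermediate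
15 | (7R,8R)-α-hydroxy Weinreb amide | CON(C)C(=O)[C@](C)(O)[C@H](O[Si](C)(C)C(C)(C)C)C(CO[Si](C)(C)C(C)(C)C)C=C | intermediate
16 | γ-hydroxy methyl ketone | CON(C)C(=O)[C@](C)(O)[C@H](O[Si](C)(C)C(C)(C)C)C(CO[Si](C)(C)C(C)(C)C)C(C)=O | intermediate
17 | (7R,8R)-2-methyl-4,5-dihydrofuran, bis-TBS | CON(C)C(=O)[C@]1(C)OC(C)=C(CO[Si](C)(C)C(C)(C)C)[C@H]1O[Si](C)(C)C(C)(C)C | intermediate
18 | primary allylic alcohol | CON(C)C(=O)[C@]1(C)OC(C)=C(CO)[C@H]1O[Si](C)(C)C(C)(C)C | intermediate
19 | dienoate ester | CON(C)C(=O)[C@]1(C)OC(C)=C(COC(=O)/C=C/C(C)=C/[C@@H](C)CC)[C@H]1O[Si](C)(C)C(C)(C)C | intermediate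
20 | chloro-ynone ester | ClCC#CC(=O)[C@]1(C)OC(C)=C(COC(=O)/C=C/C(C)=C/[C@@H](C)CC)[C@H]1O[Si](C)(C)C(C)(C)C | intermediate
21 | propargylic phosphonium chloride | [Cl-].O=C(C#CC[P+](c1ccccc1)(c1ccccc1)c1ccccc1)[C@]1(C)OC(C)=C(COC(=O)/C=C/C(C)=C/[C@@H](C)CC)[C@H]1O[Si](C)(C)C(C)(C)C | intermediate
22 | allenyl phosphonium chloride | [Cl-].O=C(C=C=C[P+](c1ccccc1)(c1ccccc1)c1ccccc1)[C@]1(C)OC(C)=C(COC(=O)/C=C/C(C)=C/[C@@H](C)CC)[C@H]1O[Si](C)(C)C(C)(C)C | intermediate
23 | ring A ylide (7R,8R,8aS), bridged exocyclic enol ether | C=C1O[C@@]2(C)C(=O)C=C(C=P(c3ccccc3)(c3ccccc3)c3ccccc3)[C@]1(COC(=O)/C=C/C(C)=C/[C@@H](C)CC)[C@H]2O[Si](C)(C)C(C)(C)C | intermediate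
24 | bridged enol ether with rings A and B closed | C=C1O[C@@]2(C)C(=O)C=C3C=C(/C=C/C(C)=C/[C@@H](C)CC)OC[C@]31[C@H]2O[Si](C)(C)C(C)(C)C | intermediate
25 | (7R,8R,8aS)-8-O-TBS-5-deschloro target | CC[C@H](C)/C=C(C)/C=C/C1=CC2=CC(=O)[C@](C)(O)[C@H](O[Si](C)(C)C(C)(C)C)[C@@]2(C(C)=O)CO1 | intermediate
26 | 8-O-TBS ether of the target | CC[C@H](C)/C=C(C)/C=C/C1=CC2=C(Cl)C(=O)[C@](C)(O)[C@H](O[Si](C)(C)C(C)(C)C)[C@@]2(C(C)=O)CO1 | intermediate
27 | CNP0307047.1 | CC[C@H](C)/C=C(C)/C=C/C1=CC2=C(Cl)C(=O)[C@](C)(O)[C@H](O)[C@@]2(C(C)=O)CO1 | target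

**Step count and risks**

Total step count: 18. Longest linear sequence: 13 steps (steps 6 to 18, from 8).

Steps most likely to fail:

1. **Step 16.**
   - Risk: the enol ether may be too weak a nucleophile for the allenyl phosphonium ion. The ylide and the phosphonium ion may oligomerise, or the stabilised ylide may olefinate the ester too slowly.
   - Fallback (known chemistry, the two bonds made in separate events): from 19, 1-propynylmagnesium bromide gives the methyl ynone F1.
   - [JohnPhosAu(NCMe)]SbF6 (cat.) and MeOH in CH2Cl2 close ring A by 6-endo-dig carbocyclisation of the enol ether onto the gold-activated ynone. This gives the bridged methyl ketal F2, in which the acetyl group is masked and C4H3 is the only acidic site.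
   - LiN(SiMe3)2 then triggers a vinylogous Baker–Venkataraman O-to-C acyl transfer from O2 to C4. Aqueous HCl in THF closes ring B by cyclodehydration and hydrolyses the ketal, which comes back to the route at 25.

2. **Step 12.**
   - Risk: the dehydration may stop at the exocyclic enol ether, or the warm acid may ionise the allylic silyloxy groups of the product.
   - Fallback (ring made by haloetherification instead of dehydration): from 15, I2 and NaHCO3 in MeCN give the 5-exo iodoether F3.
   - DBU removes hydrogen iodide to give the exocyclic enol ether F4.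
   - RuHCl(CO)(PPh3)3 (cat.) moves the double bond into the ring, which comes back to the route at 17 and bypasses 16.

3. **Step 15.**
   - Risk: the hindered amide on the quaternary C7 may react too slowly, so that the Grignard reagent decomposes or attacks the dienoate.
   - Fallback (aldehyde addition and oxidation instead of acyl substitution, before the ester is present): from 17, i-Bu2AlH at −78 °C gives the aldehyde F5.
   - 3-Chloroprop-1-ynyllithium adds to give the propargylic alcohol F6 (C6 epimers), and TBAF frees the primary hydroxyl to give the diol F7.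
   - Steglich esterification with 5 at the primary hydroxyl gives the ester alcohol F8, and Dess–Martin oxidation comes back to the route at 20.

Further compounds
F1 | step 16 | methyl ynone | CC#CC(=O)[C@]1(C)OC(C)=C(COC(=O)/C=C/C(C)=C/[C@@H](C)CC)[C@H]1O[Si](C)(C)C(C)(C)C
F2 | step 16 | bridged methyl ketal with ring A closed (ketal centre not specified) | COC1(C)O[C@@]2(C)C(=O)C=C(C)[C@]1(COC(=O)/C=C/C(C)=C/[C@@H](C)CC)[C@H]2O[Si](C)(C)C(C)(C)C
F3 | step 12 | 5-exo iodoether | CON(C)C(=O)[C@]1(C)OC(CI)C(CO[Si](C)(C)C(C)(C)C)[C@H]1O[Si](C)(C)C(C)(C)C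
F4 | step 12 | exocyclic enol ether | CON(C)C(=O)[C@]1(C)OC(=C)C(CO[Si](C)(C)C(C)(C)C)[C@H]1O[Si](C)(C)C(C)(C)C
F5 | step 15 | C6 aldehyde | O=C[C@]1(C)OC(C)=C(CO[Si](C)(C)C(C)(C)C)[C@H]1O[Si](C)(C)C(C)(C)C
F6 | step 15 | propargylic alcohol, bis-TBS | ClCC#CC(O)[C@]1(C)OC(C)=C(CO[Si](C)(C)C(C)(C)C)[C@H]1O[Si](C)(C)C(C)(C)C
F7 | step 15 | diol | ClCC#CC(O)[C@]1(C)OC(C)=C(CO)[C@H]1O[Si](C)(C)C(C)(C)C
F8 | step 15 | ester alcohol | ClCC#CC(O)[C@]1(C)OC(C)=C(COC(=O)/C=C/C(C)=C/[C@@H](C)CC)[C@H]1O[Si](C)(C)C(C)(C)C
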